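## The problem

Target 24 is an achiral trimer. An enolised 2-butanoyl-6,6-dimethylcyclohexane-1,3,5-trione (ring A), a butanoylphloroglucinol (ring B) and a butanoyl-methylphloroglucinol (ring C) are joined in a row by two CH2 bridges, with no ring fused to another. The task is therefore to place the substituents correctly on three six-membered rings and to make two aryl–CH2 bonds between defined partners. There is no stereocentre in 24, so nothing has to be controlled or relayed; stereogenic atoms that appear in intermediates (C4 of a cyclobutenone, sp3 ring carbons before aromatisation) only have to be erasable. Ring C is hexasubstituted: c1 carries the bridge, c2 OH, c3 CH3, c4 OH, c5 the butanoyl group and c6 OH. Ring B carries three different carbon groups on alternate carbons (b1 the bridge to ring A, b3 the bridge to ring C, b5 butanoyl) between three hydroxyls. The free polyphenols and the enolised trione oxidise easily, the electron-rich aryl–CH2–aryl bonds are cleaved by strong acid while the rings are not yet acylated, and hot alkali fragments the bridges and re-adds them, which scrambles the partners. Joining two different phloroglucinols with a one-carbon electrophile gives both homodimers beside the cross product, so each bridge should be made from partners whose roles are fixed. The handle for a ring synthesis is the alternation in ring C: the oxygens at c2, c4 and c6 correspond to a ketene carbonyl carbon, the enol ether carbon of a 3-alkoxycyclobutenone and the oxygen-bearing carbon of a siloxyalkyne, c3–CH3 is the substituent at C4 of the cyclobutenone, c1 with its CH2–aryl arm is the second alkyne carbon, and c5 stays C–H for the acyl group.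

## Retrosynthesis

The bridge between ring A and b1 is cut first, which gives the B–C dimer 18 and butyrylfilicinic acid 21 plus one carbon. This cut is preferred to the b3–CH2–c1 cut because 21 is a simple monomer and because b1 is the only unsubstituted ring carbon of 18, so only one site can react. The forward reaction must fix the roles: 21 is first turned into its aminomethyl derivative 22, which releases the methylidene trione 23 only when 18 is present to capture it.

Dimer 18 is traced back to its fully O-alkylated form 17 (five methyl ethers, one ethyl ether), and 17 to the acyl-free pentaether 16 by removing both butanoyl groups. Acylating before dealkylating is preferred to the reverse order because the unacylated hexaphenol would be the species most prone to oxidation and acid cleavage of the bridge. Ring B of 16 is symmetrical about the bridge, so its acylation has no regiochemical question, and c5 is the only free carbon of ring C. The forward reaction has to give one acyl group per ring and must not cleave the bridge.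

Pentaether 16 comes from phenol 14 by exchanging the silyl group for methyl and capping the free hydroxyl, through the diol 15. This costs one operation and removes both the acidic OH and the bulky silyl ether next to c5 before the Friedel–Crafts step.

Phenol 14 is cut at c1–c2, c2–c3 and c5–c6 into cyclobutenone 9 and siloxyalkyne 5. This is the disconnection that carries the plan. It takes ring C apart into a four-carbon and a two-carbon piece, puts every substituent of the ring in place by connectivity, and makes the bridge to ring B part of the alkyne, so that this bridge needs no phenol coupling at all. The precursors are far simpler: 9 has four ring carbons and 5 is an arylacetic acid derivative. The forward reaction must deliver the right orientation in the ketene–alkyne cycloaddition.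

Siloxyalkyne 5 is cut at the Si–O bond and at the bond between its two alkyne carbons, leading through ynolate 4 and enolate 3 to ester 2 and to acid 1. The Kowalski homologation turns an ester into exactly this kind of ynolate in one flask, which is shorter than building the terminal alkyne and oxidising it. Cyclobutenone 9 is cut across the four-membered ring into methylketene 8, made from propanoyl chloride 6, and ethoxyethyne 7.

Butyrylfilicinic acid 21 is cut at its two C–CH3 bonds to 1-(2,4,6-trihydroxyphenyl)butan-1-one 20, and 20 at the aryl–acyl bond to phloroglucinol 19. Putting the acyl group on first is preferred because it leaves two equivalent ring carbons and directs the double methylation to one of them.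

## Roads not taken

Alternative 1: Ring A would be made last, on a finished B–C unit. The ring is cut at two C–C bonds so that it falls into methyl 2,2-dimethyl-3-oxobutanoate A2 and the dihydrocoumarin A3, 6-butanoyl-8-[(3-butanoyl-2,4,6-trihydroxy-5-methylphenyl)methyl]-5,7-dihydroxy-3,4-dihydrochromen-2-one, in which one phenol oxygen of ring B and the future bridge carbon are tied up in a lactone. Forward, the methyl ketone enolate of A2 opens the lactone (Claisen condensation), the former lactone alpha carbon attacks the methyl ester (Dieckmann condensation), and the enolised trione A1 results with the ring B phenol set free. Its merit is that the bridge between rings A and B is the benzylic carbon of the lactone, so it is made without any one-carbon coupling of two phenols and without homodimers; in this respect the road is better than step 10 of the chosen plan. Its weak points are three. A1 still lacks the butanoyl group of ring A, and C-acylation of an enolised trione beside six phenols competes with O-acylation. The Claisen step needs strong base in the presence of phenols and of two aryl ketones with acidic alpha protons, so A3 would have to be fully protected and deprotected again. And A3 must itself be made from a B–C dimer whose bridge still has to be built. The chosen plan sets against the clean bridge of this road that its ring A arrives as 21 with the acyl group in place after two steps, and that its other bridge is built into ring C by the ring construction.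

Alternative 2: Here ring B is the ring that is built, by cutting b3–b4 and b5–b6. The diene 1-ethoxy-3-(trimethylsilyloxy)-4-[(2,4,6-trimethoxy-3-methylphenyl)methyl]cyclohexa-1,3-diene A5 and the push–pull alkyne 1-ethoxyhex-1-yn-3-one A6 would combine in a Diels–Alder reaction, the bicyclo[2.2.2]octadiene would lose ethylene on heating (Alder–Rickert), and desilylation would give phenol A4. Its merits are that the butanoyl group of ring B comes in with the alkyne in a fixed position relative to the bridge, that b1 is left free, and that the polarisation of both partners is matched. No Friedel–Crafts acylation of ring B is needed and over-acylation cannot occur, which is better than step 6 of the chosen plan. Ring C enters as a ready-made permethylated arene, which is economical. Its weak points are that A5 is a sensitive diene needing several steps of its own, that A6 may polymerise at the temperature needed for loss of ethylene, that ring C in A4 still lacks its butanoyl group and must be acylated on the acid-sensitive diarylmethane anyway, and that five ethers, two of them ethyl, remain to be cleaved. The chosen plan accepts one joint Friedel–Crafts step for both rings, in which the symmetry of ring B removes the regiochemical question, and offers key-step partners that are one and two steps from commercial compounds.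

Alternative 3: The same type of annulation would be used for ring A. 3-Ethoxy-4,4-dimethyl-2-[(2,4,6-trimethoxyphenyl)methyl]cyclobut-2-en-1-one A8 and ethynyloxy(triisopropyl)silane A9 would give, through ring opening, [2+2] addition, second ring opening and six-electron closure, the dienone A7, which cannot aromatise because of its gem-dimethyl carbon. Its merits are that ring A is obtained directly in dearomatised form with both enol oxygens differentiated, that the gem-dimethyl group needs no C-methylation, and that the bridge to ring B is a substituent of the cyclobutenone and therefore unambiguous, as in Alternative 1. Its weak points are that the electrocyclisation must form a quaternary carbon without aromatisation as driving force, that the terminal siloxyalkyne A9 is less stable than an internal one, and that the ring A butanoyl group must then be put on the one C–H carbon of a bis-enol ether or free trione, again with O- against C-acylation. Ring C would also have to be joined to ring B afterwards by a coupling of two phenols, which brings the homodimer problem back at the bridge where the chosen plan avoids it. Ring A is moreover the ring that classical chemistry gives most cheaply (21 in two steps), so the annulation would be spent where it saves least. In precedent the two roads are equal; the chosen plan has aromatisation as driving force and must set a Mannich-type coupling for the A–B bridge against the built-in bridge of this road.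

Key step: step 4

Remark on the chemistry (assumption): 2-(2,4,6-trimethoxyphenyl)acetic acid, ethoxyethyne (as its hexane solution) and anhydrous phloroglucinol are taken as purchasable, and the enolised trione ring A is written throughout in the tautomer of the target structure.

## Route

Step 1
Reactants: 1 2-(2,4,6-trimethoxyphenyl)acetic acid
Product: 2 methyl 2-(2,4,6-trimethoxyphenyl)acetate
Conditions: MeI, K2CO3, DMF, rt
Reagents that add atoms: iodomethane, CI
Why: O-alkylation of the carboxylate (SN2 on iodomethane) under weakly basic conditions keeps acid away from the electron-rich arene; the ester is the substrate of the Kowalski homologation that follows.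

Step 2
Reactants: 2 methyl 2-(2,4,6-trimethoxyphenyl)acetate
Product: 5 triisopropyl[3-(2,4,6-trimethoxyphenyl)prop-1-yn-1-yloxy]silane, via dibromo enolate 3 (not isolated), via lithium ynolate 4 (not isolated)
Conditions: CH2Br2, lithium 2,2,6,6-tetramethylpiperidide, THF, −78 °C; n-BuLi, −78 °C to rt; then i-Pr3SiOTf, −78 to 0 °C
Reagents that add atoms: dibromomethane, BrCBr; triisopropylsilyl trifluoromethanesulfonate, CC(C)[Si](OS(=O)(=O)C(F)(F)F)(C(C)C)C(C)C
Why: Kowalski ester homologation to an ynolate: dibromomethyllithium adds to the ester, the dibromomethyl ketone is held as enolate 3, bromine–lithium exchange triggers the 1,2-shift of the arylmethyl group to ynolate 4, and the bulky silyl triflate silylates on oxygen to give the ynol silyl ether; the di-ortho-substituted, electron-rich aryl group lowers the acidity of the benzylic ester protons, so addition should outrun enolisation.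

Step 3
Reactants: 6 propanoyl chloride, 7 ethoxyethyne
Product: 9 3-ethoxy-4-methylcyclobut-2-en-1-one (racemic), via methylketene 8 (not isolated)
Conditions: Et3N, Et2O, 0 °C to rt, slow addition of 6 to excess 7
Reagents that add atoms: none
Why: Dehydrochlorination gives methylketene 8, which undergoes the known [2+2] cycloaddition with the alkoxyalkyne, the ketene carbonyl carbon bonding to the terminal alkyne carbon, so that ethoxy ends at C3 and methyl at C4; the new stereocentre forms racemic and is erased in step 4.

Step 4
Reactants: 9 3-ethoxy-4-methylcyclobut-2-en-1-one (racemic), 5 triisopropyl[3-(2,4,6-trimethoxyphenyl)prop-1-yn-1-yloxy]silane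
Product: 14 3-ethoxy-2-methyl-5-(triisopropylsilyloxy)-6-[(2,4,6-trimethoxyphenyl)methyl]phenol, via vinylketene 10 (not isolated), via vinylcyclobutenone 11 (not isolated), via dienylketene 12 (not isolated), via cyclohexadienone 13 (not isolated)
Conditions: 9 (1.5 equiv), toluene, sealed tube, 80 °C then 110 °C, argon
Reagents that add atoms: none
Why: Heating opens 9 by reversible four-electron electrocyclic ring opening to the (2-ethoxyvinyl)ketene 10, which adds across the alkyne of 5 in a [2+2] cycloaddition to give 11. Cyclobutenone 11 opens again (four-electron) to dienylketene 12, and six-electron electrocyclisation between the ketene carbon and the methyl-bearing diene terminus closes ring C (bond c2–c3) to cyclohexadienone 13, which tautomerises to phenol 14. This is the Danheiser benzannulation of a cyclobutenone with a siloxyalkyne; the 3-ethoxy group is a substituent change within that class, but it stabilises 9 as a vinylogous ester, which is why the temperature is raised to 110 °C. The one selectivity needed is the orientation of the [2+2] step: the ketene carbonyl carbon must bond to the arylmethyl-bearing alkyne carbon (c2–c1) and the ketene alpha carbon to the siloxy carbon (c5–c6), and the polarisation of the ynol ether, whose carbon remote from oxygen is the nucleophilic one, secures this. Only the isomer of 12 with the ketene and ethoxypropenyl arms cis can cyclise, and since the ring openings are reversible the material should funnel through it. No stereocentre survives: the racemic centres of 9, 11 and 13 all become sp2 ring carbons of 14. The product carries three different oxygens (free OH at c2, OEt at c4, OSi(i-Pr)3 at c6), methyl at c3, the bridge at c1 and hydrogen at c5, all fixed by the connectivity of the two partners.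

Step 5
Reactants: 14 3-ethoxy-2-methyl-5-(triisopropylsilyloxy)-6-[(2,4,6-trimethoxyphenyl)methyl]phenol
Product: 16 1-ethoxy-3,5-dimethoxy-2-methyl-4-[(2,4,6-trimethoxyphenyl)methyl]benzene, via resorcinol 15 (not isolated)
Conditions: n-Bu4NF, THF, 0 °C; then MeI, K2CO3, DMF, rt
Reagents that add atoms: iodomethane, CI
Why: Fluoride cleaves the aryl silyl ether and both phenols are then O-methylated (Williamson ether synthesis; the dipolar aprotic solvent favours O- over C-alkylation); this removes the acidic OH groups and the bulky silyl ether next to c5 before the Friedel–Crafts step.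

Step 6
Reactants: 16 1-ethoxy-3,5-dimethoxy-2-methyl-4-[(2,4,6-trimethoxyphenyl)methyl]benzene
Product: 17 1-[3-[(3-butanoyl-4-ethoxy-2,6-dimethoxy-5-methylphenyl)methyl]-2,4,6-trimethoxyphenyl]butan-1-one
Conditions: n-PrCOCl (2.2 equiv), SnCl4, CH2Cl2, −20 to 0 °C
Reagents that add atoms: butanoyl chloride, CCCC(=O)Cl
Why: Friedel–Crafts acylation: c5 of ring C and the two equivalent free carbons of ring B each lie ortho to two alkoxy groups and para to a third; the first acyl group deactivates its own ring, so the second should enter the other ring and give one butanoyl group per ring, while the mild Lewis acid and low temperature limit acid cleavage of the diarylmethane.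

Step 7
Reactants: 17 1-[3-[(3-butanoyl-4-ethoxy-2,6-dimethoxy-5-methylphenyl)methyl]-2,4,6-trimethoxyphenyl]butan-1-one
Product: 18 1-[3-[(3-butanoyl-2,4,6-trihydroxy-5-methylphenyl)methyl]-2,4,6-trihydroxyphenyl]butan-1-one
Conditions: BBr3 (excess), CH2Cl2, −78 °C to rt; aqueous work-up, argon
Reagents that add atoms: none
Why: Lewis acid dealkylation of aryl alkyl ethers with BBr3; the four ethers ortho to a ketone should go first by chelation and the two ethers para to a ketone need the excess and room temperature, while the acylated rings resist ipso protonation, which should keep the bridge intact.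

Step 8
Reactants: 19 benzene-1,3,5-triol
Product: 20 1-(2,4,6-trihydroxyphenyl)butan-1-one
Conditions: n-PrCOCl, AlCl3, CH2Cl2–PhNO2, rt to 40 °C
Reagents that add atoms: butanoyl chloride, CCCC(=O)Cl
Why: Friedel–Crafts C-acylation of phloroglucinol; the first acyl group deactivates the ring towards a second acylation.

Step 9
Reactants: 20 1-(2,4,6-trihydroxyphenyl)butan-1-one
Product: 21 2-butanoyl-3,5-dihydroxy-6,6-dimethylcyclohexa-2,4-dien-1-one
Conditions: NaOMe, MeI, MeOH, 0 °C to rt
Reagents that add atoms: iodomethane, CI
Why: Dearomatising C-methylation of the acylphloroglucinol anion in a protic solvent; the first methyl group raises the nucleophilicity of its own carbon, so the second should enter at the same position and give the gem-dimethyl enolised trione, with under- and over-methylated by-products removed on purification.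

Step 10
Reactants: 21 2-butanoyl-3,5-dihydroxy-6,6-dimethylcyclohexa-2,4-dien-1-one, 18 1-[3-[(3-butanoyl-2,4,6-trihydroxy-5-methylphenyl)methyl]-2,4,6-trihydroxyphenyl]butan-1-one
Product: 24 2-butanoyl-4-[[3-butanoyl-5-[(3-butanoyl-2,4,6-trihydroxy-5-methylphenyl)methyl]-2,4,6-trihydroxyphenyl]methyl]-3,5-dihydroxy-6,6-dimethylcyclohexa-2,4-dien-1-one, via Mannich base 22 (not isolated), via methylidene trione 23 (not isolated)
Conditions: 21 and Me2N=CH2+ I− (1.3 equiv each), NaOAc, MeCN, 0 °C to rt; then 18, 60 °C, argon
Reagents that add atoms: dimethylmethylideneammonium iodide, C[N+](C)=C.[I-]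
Why: Mannich reaction at the only C–H carbon between the two enol carbons of 21 gives 22, which on warming loses dimethylamine to the methylidene trione 23; this strong Michael acceptor is captured by b1, the only unsubstituted ring carbon of 18 (Michael addition, then re-aromatisation), and pre-forming 22 fixes 21 as the electrophile and should keep the symmetrical dimers low.

## Compound list

1 | 2-(2,4,6-trimethoxyphenyl)acetic acid | COc1cc(OC)c(CC(=O)O)c(OC)c1 | starting material
2 | methyl 2-(2,4,6-trimethoxyphenyl)acetate | COC(=O)Cc1c(OC)cc(OC)cc1OC | intermediate
3 | lithium 1,1-dibromo-3-(2,4,6-trimethoxyphenyl)prop-1-en-2-olate | [Li+].[O-]C(Cc1c(OC)cc(OC)cc1OC)=C(Br)Br | intermediate (not isolated)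
4 | lithium 3-(2,4,6-trimethoxyphenyl)prop-1-yn-1-olate | [Li+].[O-]C#CCc1c(OC)cc(OC)cc1OC | intermediate (not isolated)
5 | triisopropyl[3-(2,4,6-trimethoxyphenyl)prop-1-yn-1-yloxy]silane | COc1cc(OC)c(CC#CO[Si](C(C)C)(C(C)C)C(C)C)c(OC)c1 | intermediate
6 | propanoyl chloride | CCC(=O)Cl | starting material
7 | ethoxyethyne | C#COCC | starting material
8 | methylketene (prop-1-en-1-one) | CC=C=O | intermediate (not isolated)
9 | 3-ethoxy-4-methylcyclobut-2-en-1-one (racemic) | CCOC1=CC(=O)C1C | intermediate
10 | (Z)-3-ethoxypenta-1,3-dien-1-one | O=C=C/C(OCC)=C/C | intermediate (not isolated)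
11 | 4-[(Z)-1-ethoxyprop-1-enyl]-3-(triisopropylsilyloxy)-2-[(2,4,6-trimethoxyphenyl)methyl]cyclobut-2-en-1-one (racemic) | O=C1C(Cc2c(OC)cc(OC)cc2OC)=C(O[Si](C(C)C)(C(C)C)C(C)C)C1/C(OCC)=C/C | intermediate (not isolated)
12 | (3E,5Z)-5-ethoxy-3-(triisopropylsilyloxy)-2-[(2,4,6-trimethoxyphenyl)methyl]hepta-1,3,5-trien-1-one | O=C=C(Cc1c(OC)cc(OC)cc1OC)/C(O[Si](C(C)C)(C(C)C)C(C)C)=C\C(OCC)=C\C | intermediate (not isolated)
13 | 5-ethoxy-6-methyl-3-(triisopropylsilyloxy)-2-[(2,4,6-trimethoxyphenyl)methyl]cyclohexa-2,4-dien-1-one (racemic) | CCOC1=CC(O[Si](C(C)C)(C(C)C)C(C)C)=C(Cc2c(OC)cc(OC)cc2OC)C(=O)C1C | intermediate (not isolated)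
14 | 3-ethoxy-2-methyl-5-(triisopropylsilyloxy)-6-[(2,4,6-trimethoxyphenyl)methyl]phenol | CCOc1cc(O[Si](C(C)C)(C(C)C)C(C)C)c(Cc2c(OC)cc(OC)cc2OC)c(O)c1C | intermediate
15 | 5-ethoxy-4-methyl-2-[(2,4,6-trimethoxyphenyl)methyl]benzene-1,3-diol | CCOc1cc(O)c(Cc2c(OC)cc(OC)cc2OC)c(O)c1C | intermediate (not isolated)
16 | 1-ethoxy-3,5-dimethoxy-2-methyl-4-[(2,4,6-trimethoxyphenyl)methyl]benzene | CCOc1cc(OC)c(Cc2c(OC)cc(OC)cc2OC)c(OC)c1C | intermediate
17 | 1-[3-[(3-butanoyl-4-ethoxy-2,6-dimethoxy-5-methylphenyl)methyl]-2,4,6-trimethoxyphenyl]butan-1-one | CCCC(=O)c1c(OCC)c(C)c(OC)c(Cc2c(OC)cc(OC)c(C(=O)CCC)c2OC)c1OC | intermediate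
18 | 1-[3-[(3-butanoyl-2,4,6-trihydroxy-5-methylphenyl)methyl]-2,4,6-trihydroxyphenyl]butan-1-one | CCCC(=O)c1c(O)c(C)c(O)c(Cc2c(O)cc(O)c(C(=O)CCC)c2O)c1O | intermediate
19 | benzene-1,3,5-triol (phloroglucinol) | Oc1cc(O)cc(O)c1 | starting material
20 | 1-(2,4,6-trihydroxyphenyl)butan-1-one | CCCC(=O)c1c(O)cc(O)cc1O | intermediate
21 | 2-butanoyl-3,5-dihydroxy-6,6-dimethylcyclohexa-2,4-dien-1-one (butyrylfilicinic acid) | CCCC(=O)C1=C(O)C=C(O)C(C)(C)C1=O | intermediate
22 | 2-butanoyl-4-[(dimethylamino)methyl]-3,5-dihydroxy-6,6-dimethylcyclohexa-2,4-dien-1-one | CCCC(=O)C1=C(O)C(CN(C)C)=C(O)C(C)(C)C1=O | intermediate (not isolated)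
23 | 2-butanoyl-3-hydroxy-6,6-dimethyl-4-methylidenecyclohex-2-ene-1,5-dione | CCCC(=O)C1=C(O)C(=C)C(=O)C(C)(C)C1=O | intermediate (not isolated)
24 | 2-butanoyl-4-[[3-butanoyl-5-[(3-butanoyl-2,4,6-trihydroxy-5-methylphenyl)methyl]-2,4,6-trihydroxyphenyl]methyl]-3,5-dihydroxy-6,6-dimethylcyclohexa-2,4-dien-1-one | CCCC(=O)C1=C(O)C(Cc2c(O)c(Cc3c(O)c(C)c(O)c(C(=O)CCC)c3O)c(O)c(C(=O)CCC)c2O)=C(O)C(C)(C)C1=O | target

## Step count and risks

Total: 10 steps. Longest linear sequence: 7 steps (steps 1, 2, 4, 5, 6, 7, 10); step 3 and steps 8–9 are side branches.

Step 4 (key step). The most likely failure is a ring opening of 9 that is too slow, because the 3-ethoxy group stabilises the cyclobutenone as a vinylogous ester. At the temperature then needed, 5 may decay by silyl migration from oxygen to carbon or by oligomerisation, and the product phenol may be acylated by ketene intermediates. Fallback: it sets out from siloxyalkyne 5 and generates vinylketene 10 at room temperature without the cyclobutenone. Commercial ethyl 3-oxopentanoate is converted with triethyl orthoformate and catalytic acid into ethyl (E)-3-ethoxypent-2-enoate F1, which is saponified with KOH to (E)-3-ethoxypent-2-enoic acid F2. The potassium salt of F2 with oxalyl chloride gives (E)-3-ethoxypent-2-enoyl chloride F3. Et3N removes HCl from F3 across the gamma position (1,4-elimination, a known way to vinylketenes) in the presence of 5, so that 10 is trapped as 11. Warming to 80 °C then carries 11 through 12 and 13 to 14, where the route is rejoined.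

Step 2. Deprotonation of the arylacetate at its benzylic position may compete with addition of dibromomethyllithium, and silylation of the ynolate on carbon instead of oxygen would give a silylketene. Fallback: it sets out from ester 2 and comes back at 5. One-pot reduction of 2 with diisobutylaluminium hydride (i-Bu2AlH, −78 °C) gives 2-(2,4,6-trimethoxyphenyl)acetaldehyde F4, and Ohira–Bestmann homologation (dimethyl (1-diazo-2-oxopropyl)phosphonate, K2CO3, MeOH) gives 1,3,5-trimethoxy-2-(prop-2-yn-1-yl)benzene F5. Deprotonation of the alkyne terminus with n-BuLi and oxygen transfer from lithium tert-butyl peroxide (t-BuOOLi, from t-BuOOH and LiN(SiMe3)2) gives ynolate 4, which is silylated as in step 2 to 5.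

Step 6. Acid-induced cleavage of the diarylmethane (ipso attack on one ring and loss of the stabilised alkoxybenzyl cation) may occur before both rings are deactivated. A second acylation of ring B and partial loss of methyl groups ortho to the new ketones are also possible. Fallback: it sets out from 16 and comes back at 17 without any acid. Twofold directed ortho-lithiation (s-BuLi, TMEDA, THF, −78 to −20 °C) at c5 and at one of the two equivalent ring B carbons, each flanked by two alkoxy groups, gives the c5,b5-dilithio derivative of 16 F6. Quenching F6 with N-methoxy-N-methylbutanamide gives 17.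

Step 7. Dealkylation may stop short at the two ethers that cannot chelate (c2–OMe and b2–OMe), and prolonged exposure to the Lewis acid and to HBr may cleave the bridge. Fallback: it sets out from 17 and comes back at 18 in two stages of different mechanism. BCl3 (CH2Cl2, −78 to 0 °C) cleaves only the four ethers that can chelate boron to a butanoyl oxygen and should give 1-[3-[(3-butanoyl-2,4-dihydroxy-6-methoxy-5-methylphenyl)methyl]-2,6-dihydroxy-4-methoxyphenyl]butan-1-one F7. The two remaining methyl ethers, each para to a ketone, are then removed by chloride attack at the methyl carbon under non-acidic conditions (LiCl, DMF, 130 °C), giving 18.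

Step 10. Retro-Mannich release of 21 would lead to homo-coupling with 23, and fragmentation and re-addition could scramble the existing B–C bridge under basic or prolonged conditions. Fallback: it sets out from 18 and 21 and comes back at 24 with the roles reversed. Dimethylmethylideneammonium iodide and NaOAc aminomethylate 18 at b1 to give 1-[3-[(3-butanoyl-2,4,6-trihydroxy-5-methylphenyl)methyl]-5-[(dimethylamino)methyl]-2,4,6-trihydroxyphenyl]butan-1-one F8. Warming F8 with an excess of the cheap 21 in MeCN exchanges dimethylamine for the nucleophilic ring carbon of 21 by elimination–addition and gives 24; any excess material lost then comes from 21 and not from the dimer.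

## Further compounds

F1 | step 4 | ethyl (E)-3-ethoxypent-2-enoate | CCO/C(CC)=C/C(=O)OCC
F2 | step 4 | (E)-3-ethoxypent-2-enoic acid | CCO/C(CC)=C/C(=O)O
F3 | step 4 | (E)-3-ethoxypent-2-enoyl chloride | CCO/C(CC)=C/C(=O)Cl
F4 | step 2 | 2-(2,4,6-trimethoxyphenyl)acetaldehyde | COc1cc(OC)c(CC=O)c(OC)c1
F5 | step 2 | 1,3,5-trimethoxy-2-(prop-2-yn-1-yl)benzene | COc1cc(OC)c(CC#C)c(OC)c1
F6 | step 6 | c5,b5-dilithio derivative of 16 | [Li]c1c(OCC)c(C)c(OC)c(Cc2c(OC)cc(OC)c([Li])c2OC)c1OC
F7 | step 7 | 1-[3-[(3-butanoyl-2,4-dihydroxy-6-methoxy-5-methylphenyl)methyl]-2,6-dihydroxy-4-methoxyphenyl]butan-1-one | CCCC(=O)c1c(O)c(C)c(OC)c(Cc2c(OC)cc(O)c(C(=O)CCC)c2O)c1O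
F8 | step 10 | 1-[3-[(3-butanoyl-2,4,6-trihydroxy-5-methylphenyl)methyl]-5-[(dimethylamino)methyl]-2,4,6-trihydroxyphenyl]butan-1-one | CCCC(=O)c1c(O)c(C)c(O)c(Cc2c(O)c(CN(C)C)c(O)c(C(=O)CCC)c2O)c1O
A1 | alternative 1 | 4-[[3-butanoyl-5-[(3-butanoyl-2,4,6-trihydroxy-5-methylphenyl)methyl]-2,4,6-trihydroxyphenyl]methyl]-3,5-dihydroxy-6,6-dimethylcyclohexa-2,4-dien-1-one | CC1(C)C(=O)C=C(O)C(Cc2c(O)c(Cc3c(O)c(C)c(O)c(C(=O)CCC)c3O)c(O)c(C(=O)CCC)c2O)=C1O
A2 | alternative 1 | methyl 2,2-dimethyl-3-oxobutanoate | COC(=O)C(C)(C)C(C)=O
A3 | alternative 1 | 6-butanoyl-8-[(3-butanoyl-2,4,6-trihydroxy-5-methylphenyl)methyl]-5,7-dihydroxy-3,4-dihydrochromen-2-one | O=C1CCc2c(O)c(C(=O)CCC)c(O)c(Cc3c(O)c(C)c(O)c(C(=O)CCC)c3O)c2O1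
A4 | alternative 2 | 1-[2,6-diethoxy-4-hydroxy-3-[(2,4,6-trimethoxy-3-methylphenyl)methyl]phenyl]butan-1-one | CCCC(=O)c1c(OCC)cc(O)c(Cc2c(OC)cc(OC)c(C)c2OC)c1OCC
A5 | alternative 2 | 1-ethoxy-3-(trimethylsilyloxy)-4-[(2,4,6-trimethoxy-3-methylphenyl)methyl]cyclohexa-1,3-diene | CCOC1=CC(O[Si](C)(C)C)=C(Cc2c(OC)cc(OC)c(C)c2OC)CC1
A6 | alternative 2 | 1-ethoxyhex-1-yn-3-one | CCCC(=O)C#COCC
A7 | alternative 3 | 5-ethoxy-6,6-dimethyl-3-(triisopropylsilyloxy)-4-[(2,4,6-trimethoxyphenyl)methyl]cyclohexa-2,4-dien-1-one | CCOC1=C(Cc2c(OC)cc(OC)cc2OC)C(O[Si](C(C)C)(C(C)C)C(C)C)=CC(=O)C1(C)C
A8 | alternative 3 | 3-ethoxy-4,4-dimethyl-2-[(2,4,6-trimethoxyphenyl)methyl]cyclobut-2-en-1-one | CCOC1=C(Cc2c(OC)cc(OC)cc2OC)C(=O)C1(C)C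
A9 | alternative 3 | ethynyloxy(triisopropyl)silane | C#CO[Si](C(C)C)(C(C)C)C(C)C
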